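## Retrosynthetic overview

- Target 20 comes from its silyl ether 19, and 19 from the chroman-3,3-dicarboxylate 15. The two ester carbons on C3 are activating groups only and are cleared by hydrogenolysis, decarboxylation and Barton reduction.
- The structural feature used: C2 (the O1–CH(CH3) carbon) is the α-carbon of an aryl ethyl ether at a higher oxidation level, and C4 is a diaryl methine 1,5 to it along C2–O1–C8a–C4a–C4. The C4 hydrogen can therefore be taken from the O-ethyl CH2, and that same carbon then bonds to C3.
- 15 comes from the diaryl alkylidene malonate 13 by hydride transfer and C2–C3 bond formation. The pyran ring is the only ring made (step 8); benzene ring A and the naphthalene are bought.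
- 13 comes from enol triflate 8 and naphthylzinc 12 (Negishi). 8 comes from aroyl malonate 7, made from methyl 2,6-dihydroxybenzoate 1 and dibenzyl malonate 5; 12 comes from 1,8-dimethoxynaphthalene 9.
- Benzyl esters and a silyl ether are chosen so that no base touches C3 after ring closure and no second hydridic C–H lies near C4.

Key step: step 8

Assumption: the sense of induction of the scandium–pybox catalyst in step 8 cannot be derived from precedent. It is to be established on the first run, and the enantiomer of Ph-pybox (2,6-bis[4-phenyl-4,5-dihydrooxazol-2-yl]pyridine) is taken that gives the (2R,4S) series.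

## Route

Step 1
Reactants: 1 methyl 2,6-dihydroxybenzoate
Product: 2 methyl 2-ethoxy-6-hydroxybenzoate
Conditions: EtOH (1.05 equiv), PPh3, DIAD, THF, 0 °C to rt
Reagents that add atoms: ethanol, CCO
Why: Mitsunobu etherification; once the first phenol of the symmetric diol is alkylated, the remaining hydroxyl is held in a hydrogen bond to the ester carbonyl and reacts much more slowly, so the mono-ethyl ether should be the main product.

Step 2
Reactants: 2 methyl 2-ethoxy-6-hydroxybenzoate
Product: 3 2-ethoxy-6-hydroxybenzoic acid
Conditions: KOH, MeOH/H2O, reflux; then HCl, 0 °C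
Reagents that add atoms: water (from aqueous KOH), O
Why: Saponification of a hindered benzoate needs heat but meets no other base-labile group, and cold acidification avoids decarboxylation of the electron-rich salicylic-type acid.

Step 3
Reactants: 3 2-ethoxy-6-hydroxybenzoic acid
Product: 4 tert-butyldimethylsilyl 2-[(tert-butyldimethylsilyl)oxy]-6-ethoxybenzoate
Conditions: TBSCl (2.5 equiv), imidazole, DMF, rt; used crude
Reagents that add atoms: tert-butyldimethylsilyl chloride, CC(C)(C)[Si](C)(C)Cl
Why: Silylation of both acidic hydroxyls with TBSCl/imidazole gives the silyl ether that later blocks lactonisation and a silyl ester that serves as a masked acid chloride.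

Step 4
Reactants: 4 tert-butyldimethylsilyl 2-[(tert-butyldimethylsilyl)oxy]-6-ethoxybenzoate; 5 dibenzyl malonate
Product: 7 dibenzyl 2-{2-[(tert-butyldimethylsilyl)oxy]-6-ethoxybenzoyl}propanedioate, via aroyl chloride 6 (not isolated)
Conditions: (COCl)2, DMF (cat.), CH2Cl2, 0 °C to rt, concentrate; then 5, MgCl2, Et3N, MeCN, 0 °C to rt; cold dilute HCl work-up
Reagents that add atoms: none
Why: Silyl esters give acid chlorides with oxalyl chloride/DMF without release of HCl, so the aryl silyl ether is not at risk, and the magnesium enolate of the malonate (MgCl2/Et3N C-acylation) is acylated at carbon because the tricarbonyl product is held as a magnesium chelate.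

Step 5
Reactants: 7 dibenzyl 2-{2-[(tert-butyldimethylsilyl)oxy]-6-ethoxybenzoyl}propanedioate
Product: 8 dibenzyl 2-{[2-(tert-butyldimethylsilyloxy)-6-ethoxyphenyl](trifluoromethanesulfonyloxy)methylidene}propanedioate
Conditions: Tf2O, i-Pr2NEt, CH2Cl2, −78 to 0 °C
Reagents that add atoms: trifluoromethanesulfonic anhydride, O=S(=O)(OS(=O)(=O)C(F)(F)F)C(F)(F)F
Why: O-sulfonylation of the enolised tricarbonyl compound at the ketone oxygen gives the enol triflate, and because the two esters are identical there is no alkene geometry to control.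

Step 6
Reactants: 9 1,8-dimethoxynaphthalene
Product: 10 4-bromo-1,8-dimethoxynaphthalene
Conditions: NBS (1.0 equiv), MeCN, 0 °C to rt
Reagents that add atoms: N-bromosuccinimide, O=C1CCC(=O)N1Br
Why: Electrophilic aromatic bromination goes para to a methoxy group at the unhindered C4 of the activated naphthalene, and one equivalent of NBS at low temperature should stop at the monobromide.

Step 7
Reactants: 8 dibenzyl 2-{[2-(tert-butyldimethylsilyloxy)-6-ethoxyphenyl](trifluoromethanesulfonyloxy)methylidene}propanedioate; 10 4-bromo-1,8-dimethoxynaphthalene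
Product: 13 dibenzyl 2-{[2-(tert-butyldimethylsilyloxy)-6-ethoxyphenyl](4,5-dimethoxynaphthalen-1-yl)methylidene}propanedioate, via naphthyllithium 11 (not isolated), via naphthylzinc chloride 12 (not isolated)
Conditions: 10, n-BuLi, THF, −78 °C; ZnCl2, −78 °C to rt; then 8, Pd(OAc)2 (5 mol %), SPhos (10 mol %), THF, 50 °C
Reagents that add atoms: none
Why: Bromine–lithium exchange and transmetalation give the arylzinc, which couples with the electron-poor enol triflate in a Negishi cross-coupling under zerovalent palladium carrying the bulky biaryl phosphine SPhos; the medium is anhydrous and free of base, so triflate, silyl ether and benzyl esters should survive.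

Step 8
Reactants: 13 dibenzyl 2-{[2-(tert-butyldimethylsilyloxy)-6-ethoxyphenyl](4,5-dimethoxynaphthalen-1-yl)methylidene}propanedioate
Product: 15 dibenzyl (2R,4S)-5-(tert-butyldimethylsilyloxy)-4-(4,5-dimethoxynaphthalen-1-yl)-2-methylchromane-3,3-dicarboxylate (2,4-trans), via oxocarbenium malonate zwitterion 14 (not isolated)
Conditions: Sc(OTf)3 (10 mol %), Ph-pybox (12 mol %, the enantiomer chosen for (2R,4S)-15), 4 Å MS, ClCH2CH2Cl, 60 °C
Reagents that add atoms: none
Why: Proposed new method: the scandium centre chelates the two ester carbonyls and makes C4 electrophilic, a hydride moves suprafacially from the ethoxy CH2 to C4 through a six-membered transition state ([1,5]-hydride transfer), and the resulting zwitterion 14 (scandium malonate at C3, aryl oxocarbenium ion at C2) collapses by C–C bond formation; the closest known reaction type is the Lewis-acid-catalysed hydride transfer/cyclisation of ortho-(benzyloxy)benzylidene malonates to chroman-3,3-dicarboxylates, together with its chiral-Lewis-acid versions for amine donors, none of which has been run with a diaryl-substituted acceptor or an ethyl ether donor. The pyran ring closes in a 6-endo-trig mode, C3 adding to the C2=O1 oxocarbenium bond. C4 is set in the hydride transfer: ring A stands roughly perpendicular to the tetrasubstituted alkene, with the ethoxy group over one face of C4 and the silyloxy group over the other, and the pybox-bound metal has to choose between these two rotamers, which should interconvert at 60 °C so that the step is a dynamic kinetic resolution of the aryl–alkene axis. C2 is set in the closure through a chair-like transition state with the methyl of the (E)-oxocarbenium ion equatorial and the naphthyl group pseudoaxial, away from the peri silyloxy group and gauche to only one ester, which gives the 2,4-trans isomer. The step needs chemoselectivity for the ethoxy C–H, which the substrate secures because the silyl ether, the methyl ethers and the benzyl esters have no hydridic C–H within reach of C4, and it needs the phenol to stay masked, since a free ortho-hydroxyl would lactonise onto an ester.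

Step 9
Reactants: 15 dibenzyl (2R,4S)-5-(tert-butyldimethylsilyloxy)-4-(4,5-dimethoxynaphthalen-1-yl)-2-methylchromane-3,3-dicarboxylate
Product: 17 (2R,4S)-5-(tert-butyldimethylsilyloxy)-4-(4,5-dimethoxynaphthalen-1-yl)-2-methylchromane-3-carboxylic acid (C3 epimers), via malonic diacid 16 (not isolated)
Conditions: H2 (1 atm), Pd/C, EtOAc, rt; filter; then xylenes, 135 °C
Reagents that add atoms: none
Why: Hydrogenolysis of the benzyl esters and thermal decarboxylation of the resulting malonic acid through its cyclic transition state remove the first carboxyl without any base, so no C3 enolate forms that could expel the C2 aryloxide and scramble C2; the new C3 centre is of no consequence because it is removed in step 10.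

Step 10
Reactants: 17 (2R,4S)-5-(tert-butyldimethylsilyloxy)-4-(4,5-dimethoxynaphthalen-1-yl)-2-methylchromane-3-carboxylic acid
Product: 19 tert-butyl{[(2R,4S)-4-(4,5-dimethoxynaphthalen-1-yl)-2-methylchroman-5-yl]oxy}dimethylsilane, via Barton ester 18 (not isolated)
Conditions: N-hydroxypyridine-2-thione, DCC, DMAP (cat.), CH2Cl2, rt, dark; then t-BuSH, hν (tungsten lamp), rt
Reagents that add atoms: none
Why: Barton reductive decarboxylation: the thiohydroxamate ester fragments under light to the C3 radical, which should take hydrogen from the thiol faster than it can rearrange, leaving C2 and C4 untouched.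

Step 11
Reactants: 19 tert-butyl{[(2R,4S)-4-(4,5-dimethoxynaphthalen-1-yl)-2-methylchroman-5-yl]oxy}dimethylsilane
Product: 20 (2R,4S)-4-(4,5-dimethoxynaphthalen-1-yl)-2-methylchroman-5-ol (cladonaphchrom A)
Conditions: TBAF, AcOH, THF, 0 °C to rt
Reagents that add atoms: none
Why: Fluoride cleaves the aryl silyl ether, and acetic acid buffers the phenoxide so that the electron-rich product is not exposed to base.

## Compound list

1 | methyl 2,6-dihydroxybenzoate | COC(=O)c1c(O)cccc1O | starting material
2 | methyl 2-ethoxy-6-hydroxybenzoate | CCOc1cccc(O)c1C(=O)OC | intermediate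
3 | 2-ethoxy-6-hydroxybenzoic acid | CCOc1cccc(O)c1C(=O)O | intermediate
4 | tert-butyldimethylsilyl 2-[(tert-butyldimethylsilyl)oxy]-6-ethoxybenzoate | CCOc1cccc(O[Si](C)(C)C(C)(C)C)c1C(=O)O[Si](C)(C)C(C)(C)C | intermediate
5 | dibenzyl malonate | O=C(CC(=O)OCc1ccccc1)OCc1ccccc1 | starting material
6 | 2-[(tert-butyldimethylsilyl)oxy]-6-ethoxybenzoyl chloride (not isolated) | CCOc1cccc(O[Si](C)(C)C(C)(C)C)c1C(=O)Cl | intermediate
7 | dibenzyl 2-{2-[(tert-butyldimethylsilyl)oxy]-6-ethoxybenzoyl}propanedioate | CCOc1cccc(O[Si](C)(C)C(C)(C)C)c1C(=O)C(C(=O)OCc1ccccc1)C(=O)OCc1ccccc1 | intermediate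
8 | dibenzyl 2-{[2-(tert-butyldimethylsilyloxy)-6-ethoxyphenyl](trifluoromethanesulfonyloxy)methylidene}propanedioate | CCOc1cccc(O[Si](C)(C)C(C)(C)C)c1C(OS(=O)(=O)C(F)(F)F)=C(C(=O)OCc1ccccc1)C(=O)OCc1ccccc1 | intermediate
9 | 1,8-dimethoxynaphthalene | COc1cccc2cccc(OC)c12 | starting material
10 | 4-bromo-1,8-dimethoxynaphthalene | COc1cccc2c(Br)ccc(OC)c12 | intermediate
11 | (4,5-dimethoxynaphthalen-1-yl)lithium (not isolated) | [Li]c1ccc(OC)c2c(OC)cccc12 | intermediate
12 | chloro(4,5-dimethoxynaphthalen-1-yl)zinc (not isolated) | Cl[Zn]c1ccc(OC)c2c(OC)cccc12 | intermediate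
13 | dibenzyl 2-{[2-(tert-butyldimethylsilyloxy)-6-ethoxyphenyl](4,5-dimethoxynaphthalen-1-yl)methylidene}propanedioate | COc1cccc2c(C(=C(C(=O)OCc3ccccc3)C(=O)OCc3ccccc3)c3c(OCC)cccc3O[Si](C)(C)C(C)(C)C)ccc(OC)c12 | intermediate
14 | zwitterion after hydride transfer, drawn without the metal: (S)-diaryl methine at C4, aryl oxocarbenium ion (ArO+=CHCH3) and dibenzyl malonate carbanion (not isolated) | COc1cccc2c([C@@H](c3c(O[Si](C)(C)C(C)(C)C)cccc3[O+]=CC)[C-](C(=O)OCc3ccccc3)C(=O)OCc3ccccc3)ccc(OC)c12 | intermediate
15 | dibenzyl (2R,4S)-5-(tert-butyldimethylsilyloxy)-4-(4,5-dimethoxynaphthalen-1-yl)-2-methylchromane-3,3-dicarboxylate (2,4-trans) | COc1cccc2c([C@@H]3C(C(=O)OCc4ccccc4)(C(=O)OCc4ccccc4)[C@@H](C)Oc4cccc(O[Si](C)(C)C(C)(C)C)c43)ccc(OC)c12 | intermediate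
16 | (2R,4S)-5-(tert-butyldimethylsilyloxy)-4-(4,5-dimethoxynaphthalen-1-yl)-2-methylchromane-3,3-dicarboxylic acid (not isolated) | COc1cccc2c([C@@H]3C(C(=O)O)(C(=O)O)[C@@H](C)Oc4cccc(O[Si](C)(C)C(C)(C)C)c43)ccc(OC)c12 | intermediate
17 | (2R,4S)-5-(tert-butyldimethylsilyloxy)-4-(4,5-dimethoxynaphthalen-1-yl)-2-methylchromane-3-carboxylic acid, C3 epimers | COc1cccc2c([C@@H]3C(C(=O)O)[C@@H](C)Oc4cccc(O[Si](C)(C)C(C)(C)C)c43)ccc(OC)c12 | intermediate
18 | 2-thioxopyridin-1(2H)-yl ester of 17 (not isolated) | COc1cccc2c([C@@H]3C(C(=O)ON4C=CC=CC4=S)[C@@H](C)Oc4cccc(O[Si](C)(C)C(C)(C)C)c43)ccc(OC)c12 | intermediate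
19 | tert-butyl{[(2R,4S)-4-(4,5-dimethoxynaphthalen-1-yl)-2-methylchroman-5-yl]oxy}dimethylsilane | COc1cccc2c([C@@H]3C[C@@H](C)Oc4cccc(O[Si](C)(C)C(C)(C)C)c43)ccc(OC)c12 | intermediate
20 | (2R,4S)-4-(4,5-dimethoxynaphthalen-1-yl)-2-methylchroman-5-ol, 2,4-trans (cladonaphchrom A) | COc1cccc2c([C@@H]3C[C@@H](C)Oc4cccc(O)c43)ccc(OC)c12 | target

## Step count and risks

Total steps: 11. Longest linear sequence: 10 (steps 1–5 and 7–11; step 6 is the naphthalene branch).

**Step 8 (carries the proposed method).** The hydride transfer may not start, because the electron-rich naphthyl group lowers the hydride affinity of C4 and a plain ethyl ether is a weak donor. Other failure modes are desilylation followed by lactonisation onto an ester, loss of a proton from the oxocarbenium ion to give an aryl vinyl ether, and poor discrimination between the two ring A rotamers (low enantiomeric excess).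

The fallback uses known reactions only. It sets out from 1,8-dimethoxynaphthalene 9 and returns at the target 20; the pyran ring is made first and the C4–naphthyl bond last.
- Commercial methyl (S)-3-hydroxybutanoate is converted into (S)-3-hydroxy-N-methoxy-N-methylbutanamide F1 (MeNHOMe·HCl, i-PrMgCl, THF, −20 °C).
- After deprotonation of the hydroxyl of F1 with i-PrMgCl, [2,6-bis(methoxymethoxy)phenyl]lithium F2 (from commercial 1,3-bis(methoxymethoxy)benzene, n-BuLi, THF, 0 °C) adds to the Weinreb amide to give (S)-1-[2,6-bis(methoxymethoxy)phenyl]-3-hydroxybutan-1-one F3.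
- HCl in MeOH at rt frees both phenols to give (S)-1-(2,6-dihydroxyphenyl)-3-hydroxybutan-1-one F4.
- Intramolecular Mitsunobu etherification (PPh3, DIAD, THF, 0 °C) closes the ring with inversion to (R)-5-hydroxy-2-methylchroman-4-one F5.
- NaBH4 in MeOH gives (2R)-5-hydroxy-2-methylchroman-4-ol F6 as a mixture of C4 epimers; this centre is lost in the next operation.
- Acid-catalysed Friedel–Crafts alkylation of an excess of 9 (TsOH cat., CH2Cl2, 0 °C) through the ortho-quinone-methide-type cation at C4 should give 20. The arene is expected to attack through its C4, para to methoxy, and pseudoaxially on the half-chair that keeps the C2 methyl equatorial. This is the 2,4-trans outcome known for acid-mediated arylation of 2-substituted chroman-4-ols.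

**Step 7.** Transmetalation and reductive elimination at a carbon that ends up flanked by a 2,6-disubstituted aryl and a 1-naphthyl group may be slow. Cleavage of the triflate back to 7 and protodemetalation of 12 would then take over.

The fallback sets out from aroyl malonate 7 (with naphthyllithium 11 made as in step 7) and returns at 13. It replaces palladium catalysis by a stoichiometric conjugate addition–elimination.
- 7 is converted into the enol phosphate dibenzyl 2-{[2-(tert-butyldimethylsilyloxy)-6-ethoxyphenyl][(diethoxyphosphoryl)oxy]methylidene}propanedioate F7 (NaH, ClP(O)(OEt)2, THF, 0 °C).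
- F7 is treated with lithium bis(4,5-dimethoxynaphthalen-1-yl)cuprate F8 (from two equivalents of 11 and CuI, THF, −78 to 0 °C). Substitution of enol phosphates of β-dicarbonyl compounds by diorganocuprates is a known route to β,β-disubstituted unsaturated esters and should give 13.

**Step 10.** Acylation of the thiohydroxamic acid by the hindered C3 carboxyl may stall (N-acylurea formation). The C3 radical may also undergo β-scission of the C2–O bond or a 1,2-aryl shift before hydrogen transfer.

The fallback sets out from acid 17 and returns at 19. It removes the carbon by decarbonylation instead of radical decarboxylation.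
- BH3·THF reduces 17 to [(2R,4S)-5-(tert-butyldimethylsilyloxy)-4-(4,5-dimethoxynaphthalen-1-yl)-2-methylchroman-3-yl]methanol F9.
- Dess–Martin periodinane (NaHCO3, CH2Cl2) gives (2R,4S)-5-(tert-butyldimethylsilyloxy)-4-(4,5-dimethoxynaphthalen-1-yl)-2-methylchromane-3-carbaldehyde F10, used crude.
- Stoichiometric RhCl(PPh3)3 in toluene at 110 °C (Tsuji–Wilkinson decarbonylation) should give 19.

## Further compounds

F1 | step 8 | (S)-3-hydroxy-N-methoxy-N-methylbutanamide | C[C@H](O)CC(=O)N(C)OC
F2 | step 8 | [2,6-bis(methoxymethoxy)phenyl]lithium | [Li]c1c(OCOC)cccc1OCOC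
F3 | step 8 | (S)-1-[2,6-bis(methoxymethoxy)phenyl]-3-hydroxybutan-1-one | C[C@H](O)CC(=O)c1c(OCOC)cccc1OCOC
F4 | step 8 | (S)-1-(2,6-dihydroxyphenyl)-3-hydroxybutan-1-one | C[C@H](O)CC(=O)c1c(O)cccc1O
F5 | step 8 | (R)-5-hydroxy-2-methylchroman-4-one | C[C@@H]1CC(=O)c2c(O)cccc2O1
F6 | step 8 | (2R)-5-hydroxy-2-methylchroman-4-ol, C4 epimers | C[C@@H]1CC(O)c2c(O)cccc2O1
F7 | step 7 | dibenzyl 2-{[2-(tert-butyldimethylsilyloxy)-6-ethoxyphenyl][(diethoxyphosphoryl)oxy]methylidene}propanedioate | CCOc1cccc(O[Si](C)(C)C(C)(C)C)c1C(OP(=O)(OCC)OCC)=C(C(=O)OCc1ccccc1)C(=O)OCc1ccccc1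
F8 | step 7 | lithium bis(4,5-dimethoxynaphthalen-1-yl)cuprate | [Li+].COc1cccc2c([Cu-]c3ccc(OC)c4c(OC)cccc34)ccc(OC)c12
F9 | step 10 | [(2R,4S)-5-(tert-butyldimethylsilyloxy)-4-(4,5-dimethoxynaphthalen-1-yl)-2-methylchroman-3-yl]methanol, C3 epimers | COc1cccc2c([C@@H]3C(CO)[C@@H](C)Oc4cccc(O[Si](C)(C)C(C)(C)C)c43)ccc(OC)c12
F10 | step 10 | (2R,4S)-5-(tert-butyldimethylsilyloxy)-4-(4,5-dimethoxynaphthalen-1-yl)-2-methylchromane-3-carbaldehyde, C3 epimers | COc1cccc2c([C@@H]3C(C=O)[C@@H](C)Oc4cccc(O[Si](C)(C)C(C)(C)C)c43)ccc(OC)c12
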